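**Assumption:** the target has no stereocentre and no stereogenic double bond (the prenyl alkene carries two identical methyls), so it is one achiral compound and no enantioselective step is needed. 4‑Methoxyresorcinol is taken as a catalogue compound.

## Retrosynthetic overview

- Rings A and B are bought: 4‑methoxyresorcinol 1 and homoveratric acid 2. Cutting the aryl–CO bond leads back from deoxybenzoin 3 to these two (Friedel–Crafts acylation).
- Ring C is the only ring formed. Its C‑2 comes from DMF, through enaminone 4, to give 7‑hydroxyisoflavone 5.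
- The C8 prenyl group is cut inside the side chain (ArCH2–CH=CMe2). Mannich base 6 and isobutenylboronic acid 7 combine through ortho‑quinone methide 8 to give target 9 (new step).
- Order: A and B preformed, then ring C (step 2), then C8–CH2 (step 3), then CH2–CH=CMe2 (step 4, last).

## Route

Step 1
Reactants: 1 4‑methoxybenzene‑1,3‑diol (4‑methoxyresorcinol); 2 2‑(3,4‑dimethoxyphenyl)acetic acid
Product: 3 1‑(2,4‑dihydroxy‑5‑methoxyphenyl)‑2‑(3,4‑dimethoxyphenyl)ethan‑1‑one
Conditions: BF3·OEt2 (neat, as solvent), 85 °C, 2 h; then aq. NaOAc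
Reagents that add atoms: none
Why: Friedel–Crafts (Nencki‑type) C‑acylation in BF3·OEt2 occurs at the ring position para to one OH and ortho to the other (most activated, least hindered), and the BF2‑chelated o‑hydroxyketone that forms is deactivated, so the reaction stops at monoacylation with the methyl ethers intact.

Step 2
Reactants: 3 1‑(2,4‑dihydroxy‑5‑methoxyphenyl)‑2‑(3,4‑dimethoxyphenyl)ethan‑1‑one
Product: 5 3‑(3,4‑dimethoxyphenyl)‑7‑hydroxy‑6‑methoxy‑4H‑chromen‑4‑one, via enaminone 4 (not isolated)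
Conditions: BF3·OEt2 (Lewis‑acid promoter), DMF, 50 °C; then MsCl in DMF, 80 °C, 2 h; then H2O
Reagents that add atoms: N,N‑dimethylformamide, CN(C)C=O
Why: Deoxybenzoin isoflavone synthesis, in which the Vilsmeier‑type iminium from DMF/MsCl C‑formylates the BF3‑activated benzylic methylene to enaminone 4, whose ortho‑OH adds to the β‑carbon and expels dimethylamine (addition–elimination) to close the γ‑pyranone; the free 4‑OH is tolerated and becomes the 7‑OH.

Step 3
Reactants: 5 3‑(3,4‑dimethoxyphenyl)‑7‑hydroxy‑6‑methoxy‑4H‑chromen‑4‑one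
Product: 6 8‑[(dimethylamino)methyl]‑3‑(3,4‑dimethoxyphenyl)‑7‑hydroxy‑6‑methoxy‑4H‑chromen‑4‑one
Conditions: CH2(NMe2)2 (1.3 equiv), 1,4‑dioxane, 100 °C, 3 h
Reagents that add atoms: bis(dimethylamino)methane, CN(C)CN(C)C
Why: Phenol Mannich reaction, in which the 7‑OH activates only its ortho positions and C6 is blocked by OMe, so aminomethylation goes solely to C8; ring B has no free OH and does not react with the aminal.

Step 4
Reactants: 6 8‑[(dimethylamino)methyl]‑3‑(3,4‑dimethoxyphenyl)‑7‑hydroxy‑6‑methoxy‑4H‑chromen‑4‑one; 7 (2‑methylprop‑1‑en‑1‑yl)boronic acid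
Product: 9 3‑(3,4‑dimethoxyphenyl)‑7‑hydroxy‑6‑methoxy‑8‑(3‑methylbut‑2‑en‑1‑yl)‑4H‑chromen‑4‑one, via ortho‑quinone methide 8 (not isolated)
Conditions: 7 (3 equiv), 1,4‑dioxane, 110 °C (sealed tube, Ar), 12 h; then aq. NH4Cl
Reagents that add atoms: none
Why: Proposed new method: boron‑templated deaminative alkenylation (a formal C8–H prenylation by a C1 + C4 disconnection), in which 7 binds the acidic 7‑OH and the basic nitrogen of 6, this B–O/B–N (or N–H+) activation lets dimethylamine leave to give the boron‑bound ortho‑quinone methide 8, and the 2‑methylprop‑1‑enyl group then shifts from the tetracoordinate boronate to the exocyclic CH2 through a six‑membered transition state (O7–C7–C8–CH2···Cα–B), which can only give the linear ArCH2–CH=CMe2 unit at C8 and rearomatises ring A without strong acid (so no chroman formation); the closest known reaction type is the Petasis‑type 1,4‑addition of alkenyl boronates to ortho‑quinone methides made in situ, together with thermal ortho‑quinone methide generation from 8‑aminomethyl‑7‑hydroxyisoflavones for hetero‑Diels–Alder reactions, and the combination with an unsubstituted CH2 quinone methide of a 7‑hydroxychromone, an amine leaving group and a β,β‑disubstituted alkenylboron is, as far as I know, unreported.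

## Compound list

1 | 4‑methoxybenzene‑1,3‑diol (4‑methoxyresorcinol) | COc1ccc(O)cc1O | starting material
2 | 2‑(3,4‑dimethoxyphenyl)acetic acid (homoveratric acid) | COc1ccc(CC(=O)O)cc1OC | starting material
3 | 1‑(2,4‑dihydroxy‑5‑methoxyphenyl)‑2‑(3,4‑dimethoxyphenyl)ethan‑1‑one | COc1ccc(CC(=O)c2cc(OC)c(O)cc2O)cc1OC | intermediate
4 | (E)‑1‑(2,4‑dihydroxy‑5‑methoxyphenyl)‑3‑(dimethylamino)‑2‑(3,4‑dimethoxyphenyl)prop‑2‑en‑1‑one (enaminone; geometry labile and immaterial) | CN(C)/C=C(\c1ccc(OC)c(OC)c1)C(=O)c1cc(OC)c(O)cc1O | intermediate (not isolated)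
5 | 3‑(3,4‑dimethoxyphenyl)‑7‑hydroxy‑6‑methoxy‑4H‑chromen‑4‑one (7‑hydroxy‑6,3',4'‑trimethoxyisoflavone) | COc1ccc(-c2coc3cc(O)c(OC)cc3c2=O)cc1OC | intermediate
6 | 8‑[(dimethylamino)methyl]‑3‑(3,4‑dimethoxyphenyl)‑7‑hydroxy‑6‑methoxy‑4H‑chromen‑4‑one | COc1ccc(-c2coc3c(CN(C)C)c(O)c(OC)cc3c2=O)cc1OC | intermediate
7 | (2‑methylprop‑1‑en‑1‑yl)boronic acid | CC(C)=CB(O)O | starting material
8 | 3‑(3,4‑dimethoxyphenyl)‑6‑methoxy‑8‑methylidene‑4H‑chromene‑4,7(8H)‑dione (ortho‑quinone methide, boron‑bound in the flask) | C=C1C(=O)C(OC)=CC2=C1OC=C(c1ccc(OC)c(OC)c1)C2=O | intermediate (not isolated)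
9 | 3‑(3,4‑dimethoxyphenyl)‑7‑hydroxy‑6‑methoxy‑8‑(3‑methylbut‑2‑en‑1‑yl)‑4H‑chromen‑4‑one (EANPDB:LEGU_00008) | COc1ccc(-c2coc3c(CC=C(C)C)c(O)c(OC)cc3c2=O)cc1OC | target

## Summary

Total step count: 4
Longest linear sequence: 4 steps (1 → 3 → 5 → 6 → 9)

## Steps most likely to fail, with fallbacks

**Step 4 (proposed new step).** The risks are that the quinone methide dimerises, that 7 protodeboronates before transfer, or that the amine does not leave at a useful temperature. The fallback uses known chemistry, sets out from 5 and comes back at 9. O‑Alkylation of 5 with 3‑chloro‑3‑methylbut‑1‑yne (K2CO3, KI, cat. CuI, acetone, reflux) gives 3‑(3,4‑dimethoxyphenyl)‑6‑methoxy‑7‑[(2‑methylbut‑3‑yn‑2‑yl)oxy]‑4H‑chromen‑4‑one F1. Lindlar semihydrogenation (H2, Pd/CaCO3–Pb, quinoline, EtOAc, rt) gives 3‑(3,4‑dimethoxyphenyl)‑6‑methoxy‑7‑[(2‑methylbut‑3‑en‑2‑yl)oxy]‑4H‑chromen‑4‑one F2. Aromatic Claisen rearrangement (PhNEt2, 130 °C) then gives 9, because the [3,3] shift of the tertiary allyl ether delivers the linear prenyl group to C8, the only free ortho position.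

**Step 3 (Mannich aminomethylation).** The risks are that the Mannich base loses amine early and oligomerises through the quinone methide, or that purification of the zwitterion is poor. The fallback sets out from 5 and comes back at 9, replacing aminomethylation and alkenyl transfer by halogenation and cross‑coupling. Phenoxide‑directed iodination (I2, KI, aq. NH3/EtOH, rt) gives 3‑(3,4‑dimethoxyphenyl)‑7‑hydroxy‑8‑iodo‑6‑methoxy‑4H‑chromen‑4‑one F3. An α‑selective allyl Suzuki–Miyaura coupling with 4,4,5,5‑tetramethyl‑2‑(3‑methylbut‑2‑en‑1‑yl)‑1,3,2‑dioxaborolane (bulky Pd–NHC precatalyst, KOH, THF, 70 °C) gives 9 with the linear prenyl group.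

**Step 1 (Friedel–Crafts acylation).** The risks are regioisomeric or double acylation of the very electron‑rich resorcinol and partial ether cleavage. The fallback sets out from 1 and comes back at 3, using a nitrile electrophile in place of the acid. Houben–Hoesch reaction of 1 with (3,4‑dimethoxyphenyl)acetonitrile (ZnCl2, HCl gas, Et2O, 0 °C) precipitates 1‑(2,4‑dihydroxy‑5‑methoxyphenyl)‑2‑(3,4‑dimethoxyphenyl)ethan‑1‑iminium chloride F4, which cannot react a second time. Hydrolysis (H2O, 100 °C) gives 3.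

## Further compounds

F1 | step 4 | 3‑(3,4‑dimethoxyphenyl)‑6‑methoxy‑7‑[(2‑methylbut‑3‑yn‑2‑yl)oxy]‑4H‑chromen‑4‑one | COc1ccc(-c2coc3cc(OC(C)(C)C#C)c(OC)cc3c2=O)cc1OC
F2 | step 4 | 3‑(3,4‑dimethoxyphenyl)‑6‑methoxy‑7‑[(2‑methylbut‑3‑en‑2‑yl)oxy]‑4H‑chromen‑4‑one | COc1ccc(-c2coc3cc(OC(C)(C)C=C)c(OC)cc3c2=O)cc1OC
F3 | step 3 | 3‑(3,4‑dimethoxyphenyl)‑7‑hydroxy‑8‑iodo‑6‑methoxy‑4H‑chromen‑4‑one | COc1ccc(-c2coc3c(I)c(O)c(OC)cc3c2=O)cc1OC
F4 | step 1 | 1‑(2,4‑dihydroxy‑5‑methoxyphenyl)‑2‑(3,4‑dimethoxyphenyl)ethan‑1‑iminium chloride | COc1ccc(CC(=[NH2+])c2cc(OC)c(O)cc2O)cc1OC.[Cl-]
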